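The flavanone ring C is disconnected at its aryl–carbonyl bond C4–C4a, which leads back to an (S)-3-aryl-3-aryloxypropanoate whose aryloxy part is the symmetric 3,5-bis(benzyloxy)phenyl ether (ring A). The two carbons ortho to the ether oxygen O1 are equivalent and flanked by three oxygen donors, so one acid-mediated operation (tert-butyl ester cleavage, mixed anhydride formation, intramolecular Friedel–Crafts acylation) closes ring C late, on the complete biflavonoid skeleton, as a single regioisomer and without touching C2. C2 comes from an asymmetric acetate aldol followed by Mitsunobu inversion; the 3'–6'' biaryl bond comes from a Suzuki coupling with 6-iodoapigenin tribenzyl ether.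

Key step: step 10

Remark: the target structure fixes only C2, which is (S); the tri-ortho-oxygenated 3'–6'' biaryl axis is taken to rotate freely, so no axial control is planned. In the names below, "5,7,4'-tri-O-benzylapigenin-6-yl" means 5,7-bis(benzyloxy)-2-[4-(benzyloxy)phenyl]-4-oxo-4H-chromen-6-yl.

Step 1
Reactants: 1 apigenin; 2 benzyl bromide
Product: 3 7-(benzyloxy)-2-[4-(benzyloxy)phenyl]-5-hydroxy-4H-chromen-4-one (7,4'-di-O-benzylapigenin)
Conditions: BnBr (2.2 equiv), K2CO3, DMF, rt
Reagents that add atoms: benzyl bromide (2), BrCc1ccccc1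
Why: Williamson etherification in which the 5-OH, locked in a hydrogen bond to the C4 carbonyl and the least nucleophilic phenol, stays free while the 7- and 4'-phenols are benzylated.

Step 2
Reactants: 3 7,4'-di-O-benzylapigenin; 4 N-iodosuccinimide
Product: 5 7-(benzyloxy)-2-[4-(benzyloxy)phenyl]-5-hydroxy-6-iodo-4H-chromen-4-one
Conditions: NIS (1.05 equiv), DMF, rt, dark
Reagents that add atoms: N-iodosuccinimide (4), O=C1CCC(=O)N1I
Why: Electrophilic aromatic iodination in which the free 5-OH should direct the iodine to its ortho carbon C6 rather than to C8, the regiochemistry expected for 5-hydroxy-7-alkoxyflavones under neutral conditions.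

Step 3
Reactants: 5 6-iodo-7,4'-di-O-benzylapigenin; 2 benzyl bromide
Product: 6 5,7-bis(benzyloxy)-2-[4-(benzyloxy)phenyl]-6-iodo-4H-chromen-4-one
Conditions: BnBr (1.5 equiv), K2CO3, DMF, 70 °C
Reagents that add atoms: benzyl bromide (2), BrCc1ccccc1
Why: Williamson etherification under more forcing conditions overcomes the chelation of the 5-OH and removes the last acidic phenol before the cross-coupling and the Mitsunobu step.

Step 4
Reactants: 7 3-bromo-4-hydroxybenzaldehyde; 8 bis(pinacolato)diboron
Product: 9 4-hydroxy-3-(4,4,5,5-tetramethyl-1,3,2-dioxaborolan-2-yl)benzaldehyde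
Conditions: Pd(dppf)Cl2 (3 mol%), KOAc, 1,4-dioxane, 90 °C
Reagents that add atoms: bis(pinacolato)diboron (8), CC1(C)OB(OC1(C)C)B1OC(C)(C)C(C)(C)O1
Why: Miyaura borylation of the aryl bromide, in which the weak base KOAc leaves the aldehyde intact and the product is a stable ortho-hydroxyaryl pinacol boronate.

Step 5
Reactants: 6 6-iodo-5,7,4'-tri-O-benzylapigenin; 9 4-hydroxy-3-(pinacolboryl)benzaldehyde
Product: 10 4-hydroxy-3-(5,7,4'-tri-O-benzylapigenin-6-yl)benzaldehyde
Conditions: Pd(OAc)2 (5 mol%), SPhos (10 mol%), K3PO4, toluene/H2O, 80 °C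
Reagents that add atoms: none
Why: Suzuki–Miyaura coupling in which the bulky electron-rich biarylphosphine SPhos allows oxidative addition into the doubly ortho-substituted iodide and reductive elimination to the tri-ortho-substituted biaryl, the 3'–6'' bond of the target.

Step 6
Reactants: 10 biaryl phenol aldehyde; 11 benzyl chloroformate
Product: 12 benzyl 4-formyl-2-(5,7,4'-tri-O-benzylapigenin-6-yl)phenyl carbonate
Conditions: CbzCl, Et3N, CH2Cl2, 0 °C
Reagents that add atoms: benzyl chloroformate (11), O=C(Cl)OCc1ccccc1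
Why: O-Acylation of the phenol to an aryl benzyl carbonate turns the para oxygen of ring B from a strong into a weak donor, so that the benzylic centre made next resists ionisation, and the group leaves by hydrogenolysis together with the benzyl ethers.

Step 7
Reactants: 13 tert-butyl acetate; 14 tert-butyldimethylsilyl chloride
Product: 15 tert-butyl[(1-tert-butoxyethenyl)oxy]dimethylsilane (silyl ketene acetal of tert-butyl acetate)
Conditions: LiN(iPr)2, THF, −78 °C; then TBSCl, DMPU, −78 °C to rt
Reagents that add atoms: tert-butyldimethylsilyl chloride (14), CC(C)(C)[Si](C)(C)Cl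
Why: O-Silylation of the lithium ester enolate gives the silyl ketene acetal required as the nucleophile of the Mukaiyama aldol addition.

Step 8
Reactants: 12 aryl carbonate aldehyde; 15 silyl ketene acetal
Product: 17 tert-butyl (3R)-3-[4-(benzyloxycarbonyloxy)-3-(5,7,4'-tri-O-benzylapigenin-6-yl)phenyl]-3-hydroxypropanoate, via trichlorosilyl ether 16 (not isolated)
Conditions: SiCl4 (1.5 equiv), chiral bisphosphoramide derived from N,N'-dimethyl-1,1'-binaphthyl-2,2'-diamine (5 mol%, enantiomer chosen for Re-face attack), CH2Cl2, −78 °C; then sat. aq. NaHCO3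
Reagents that add atoms: none
Why: Catalytic enantioselective Mukaiyama aldol addition in which the phosphoramide-bound trichlorosilyl cation activates the aldehyde and shields one face, so that the ketene acetal adds to the Re face and sets the (R) carbinol centre under catalyst control.

Step 9
Reactants: 17 (3R)-hydroxy ester; 18 3,5-bis(benzyloxy)phenol
Product: 19 tert-butyl (3S)-3-[3,5-bis(benzyloxy)phenoxy]-3-[4-(benzyloxycarbonyloxy)-3-(5,7,4'-tri-O-benzylapigenin-6-yl)phenyl]propanoate
Conditions: PPh3, DIAD, toluene, 0 °C to rt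
Reagents that add atoms: none
Why: Mitsunobu etherification, an SN2 displacement of the oxyphosphonium group by the phenoxide with inversion, converts the (R) alcohol into the (S) aryl ether that becomes C2 of the flavanone, the carbonate-bearing ring B disfavouring any SN1 leakage.

Step 10
Reactants: 19 (3S)-aryloxy tert-butyl ester
Product: 22 (2S)-5,7-bis(benzyloxy)-2-[4-(benzyloxycarbonyloxy)-3-(5,7,4'-tri-O-benzylapigenin-6-yl)phenyl]chroman-4-one, via carboxylic acid 20 (not isolated), via mixed trifluoroacetic anhydride 21 (not isolated)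
Conditions: TFA/CH2Cl2 (1:4), 0 °C to rt; then TFAA (3 equiv), 0 °C
Reagents that add atoms: none
Why: TFA removes the tert-butyl group as isobutene to give acid 20, TFAA converts it into mixed anhydride 21, and the acylium-like carbon C4 is attacked by the ring-A carbon ortho to the ether oxygen O1 (the future C4a), after which loss of a proton restores aromaticity. The closest known reaction type is the intramolecular Friedel–Crafts acylation of 3-aryloxypropanoic acids to chroman-4-ones. Ring C, the six-membered pyranone, is closed in the 6-exo-trig mode by electrophilic aromatic substitution. No stereocentre is formed, and C2 is not a reacting atom, so it should keep the (S) configuration set in step 9. The step needs ring A to react in preference to the other arenes and the benzylic C2–O bond to resist acid: ring A is the only ring with three oxygen donors ortho or para to the attacked carbon, its two ortho carbons are equivalent by symmetry and the only ones that can close a six-membered ring, and the carbonate on ring B withholds the para-oxygen lone pair that would otherwise let C2 ionise. Partial acid loss of the peri 5-benzyl groups would be harmless, because all benzyl groups are removed in step 11.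

Step 11
Reactants: 22 protected (2S)-flavanone–flavone
Product: 23 (2S)-2-{3-[5,7-dihydroxy-2-(4-hydroxyphenyl)-4-oxo-4H-chromen-6-yl]-4-hydroxyphenyl}-5,7-dihydroxychroman-4-one (CNP0277421.1)
Conditions: H2 (1 atm), 10% Pd/C, EtOAc/MeOH, rt, stopped when hydrogen uptake for the six benzyl groups is complete
Reagents that add atoms: none
Why: Hydrogenolysis on palladium cleaves the five benzyl ethers and the benzyl carbonate (with loss of CO2) under neutral conditions, so ring C cannot open by a base-induced retro-oxa-Michael reaction and C2 should keep its (S) configuration.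

Compound list
1 | apigenin | O=c1cc(-c2ccc(O)cc2)oc2cc(O)cc(O)c12 | starting material
2 | benzyl bromide | BrCc1ccccc1 | starting material
3 | 7-(benzyloxy)-2-[4-(benzyloxy)phenyl]-5-hydroxy-4H-chromen-4-one | O=c1cc(-c2ccc(OCc3ccccc3)cc2)oc2cc(OCc3ccccc3)cc(O)c12 | intermediate
4 | N-iodosuccinimide | O=C1CCC(=O)N1I | starting material
5 | 7-(benzyloxy)-2-[4-(benzyloxy)phenyl]-5-hydroxy-6-iodo-4H-chromen-4-one | O=c1cc(-c2ccc(OCc3ccccc3)cc2)oc2cc(OCc3ccccc3)c(I)c(O)c12 | intermediate
6 | 5,7-bis(benzyloxy)-2-[4-(benzyloxy)phenyl]-6-iodo-4H-chromen-4-one | O=c1cc(-c2ccc(OCc3ccccc3)cc2)oc2cc(OCc3ccccc3)c(I)c(OCc3ccccc3)c12 | intermediate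
7 | 3-bromo-4-hydroxybenzaldehyde | O=Cc1ccc(O)c(Br)c1 | starting material
8 | bis(pinacolato)diboron | CC1(C)OB(OC1(C)C)B1OC(C)(C)C(C)(C)O1 | starting material
9 | 4-hydroxy-3-(4,4,5,5-tetramethyl-1,3,2-dioxaborolan-2-yl)benzaldehyde | O=Cc1ccc(O)c(B2OC(C)(C)C(C)(C)O2)c1 | intermediate
10 | 4-hydroxy-3-(5,7,4'-tri-O-benzylapigenin-6-yl)benzaldehyde | O=Cc1ccc(O)c(-c2c(OCc3ccccc3)cc3oc(-c4ccc(OCc5ccccc5)cc4)cc(=O)c3c2OCc2ccccc2)c1 | intermediate
11 | benzyl chloroformate | O=C(Cl)OCc1ccccc1 | starting material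
12 | benzyl 4-formyl-2-(5,7,4'-tri-O-benzylapigenin-6-yl)phenyl carbonate | O=Cc1ccc(OC(=O)OCc2ccccc2)c(-c2c(OCc3ccccc3)cc3oc(-c4ccc(OCc5ccccc5)cc4)cc(=O)c3c2OCc2ccccc2)c1 | intermediate
13 | tert-butyl acetate | CC(=O)OC(C)(C)C | starting material
14 | tert-butyldimethylsilyl chloride | CC(C)(C)[Si](C)(C)Cl | starting material
15 | tert-butyl[(1-tert-butoxyethenyl)oxy]dimethylsilane | C=C(OC(C)(C)C)O[Si](C)(C)C(C)(C)C | intermediate
16 | tert-butyl (3R)-3-[4-(benzyloxycarbonyloxy)-3-(5,7,4'-tri-O-benzylapigenin-6-yl)phenyl]-3-(trichlorosilyloxy)propanoate (formed in the flask, not isolated) | CC(C)(C)OC(=O)C[C@@H](O[Si](Cl)(Cl)Cl)c1ccc(OC(=O)OCc2ccccc2)c(-c2c(OCc3ccccc3)cc3oc(-c4ccc(OCc5ccccc5)cc4)cc(=O)c3c2OCc2ccccc2)c1 | intermediate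
17 | tert-butyl (3R)-3-[4-(benzyloxycarbonyloxy)-3-(5,7,4'-tri-O-benzylapigenin-6-yl)phenyl]-3-hydroxypropanoate | CC(C)(C)OC(=O)C[C@@H](O)c1ccc(OC(=O)OCc2ccccc2)c(-c2c(OCc3ccccc3)cc3oc(-c4ccc(OCc5ccccc5)cc4)cc(=O)c3c2OCc2ccccc2)c1 | intermediate
18 | 3,5-bis(benzyloxy)phenol | Oc1cc(OCc2ccccc2)cc(OCc2ccccc2)c1 | starting material
19 | tert-butyl (3S)-3-[3,5-bis(benzyloxy)phenoxy]-3-[4-(benzyloxycarbonyloxy)-3-(5,7,4'-tri-O-benzylapigenin-6-yl)phenyl]propanoate | CC(C)(C)OC(=O)C[C@H](Oc1cc(OCc2ccccc2)cc(OCc2ccccc2)c1)c1ccc(OC(=O)OCc2ccccc2)c(-c2c(OCc3ccccc3)cc3oc(-c4ccc(OCc5ccccc5)cc4)cc(=O)c3c2OCc2ccccc2)c1 | intermediate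
20 | (3S)-3-[3,5-bis(benzyloxy)phenoxy]-3-[4-(benzyloxycarbonyloxy)-3-(5,7,4'-tri-O-benzylapigenin-6-yl)phenyl]propanoic acid (formed in the flask, not isolated) | OC(=O)C[C@H](Oc1cc(OCc2ccccc2)cc(OCc2ccccc2)c1)c1ccc(OC(=O)OCc2ccccc2)c(-c2c(OCc3ccccc3)cc3oc(-c4ccc(OCc5ccccc5)cc4)cc(=O)c3c2OCc2ccccc2)c1 | intermediate
21 | mixed anhydride of acid 20 and trifluoroacetic acid (formed in the flask, not isolated) | O=C(OC(=O)C(F)(F)F)C[C@H](Oc1cc(OCc2ccccc2)cc(OCc2ccccc2)c1)c1ccc(OC(=O)OCc2ccccc2)c(-c2c(OCc3ccccc3)cc3oc(-c4ccc(OCc5ccccc5)cc4)cc(=O)c3c2OCc2ccccc2)c1 | intermediate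
22 | (2S)-5,7-bis(benzyloxy)-2-[4-(benzyloxycarbonyloxy)-3-(5,7,4'-tri-O-benzylapigenin-6-yl)phenyl]chroman-4-one | O=C1C[C@@H](c2ccc(OC(=O)OCc3ccccc3)c(-c3c(OCc4ccccc4)cc4oc(-c5ccc(OCc6ccccc6)cc5)cc(=O)c4c3OCc3ccccc3)c2)Oc2cc(OCc3ccccc3)cc(OCc3ccccc3)c21 | intermediate
23 | (2S)-2-{3-[5,7-dihydroxy-2-(4-hydroxyphenyl)-4-oxo-4H-chromen-6-yl]-4-hydroxyphenyl}-5,7-dihydroxychroman-4-one (CNP0277421.1) | O=C1C[C@@H](c2ccc(O)c(-c3c(O)cc4oc(-c5ccc(O)cc5)cc(=O)c4c3O)c2)Oc2cc(O)cc(O)c21 | target

Total step count: 11.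
Longest linear sequence: 9 steps (steps 1, 2, 3, 5, 6, 8, 9, 10 and 11, from apigenin).

Steps most likely to fail

1. Step 9 (Mitsunobu etherification). The oxyphosphonium intermediate can lose a proton from the acidic CH2 next to the ester and eliminate to the tert-butyl cinnamate. The phloroglucinol-type phenol can also react through carbon instead of oxygen, and any ionisation at the benzylic carbon would erode the inversion. The fallback sets out from aldehyde 12 and comes back to the route at ether 19. The aldol of step 8 would be repeated with the antipodal bisphosphoramide, which gives, through tert-butyl (3S)-3-aryl-3-(trichlorosilyloxy)propanoate F1, the (3S)-hydroxy ester F2. F2 would then be O-arylated with retention of configuration by a Chan–Lam coupling with commercial 3,5-bis(benzyloxy)phenylboronic acid (Cu(OAc)2 20 mol%, pyridine, 4 Å molecular sieves, air, CH2Cl2, rt). In that reaction the carbinol C–O bond is never broken, so neither elimination through an activated hydroxyl nor substitution at the benzylic carbon is involved.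

2. Step 10 (key ring closure). Intermolecular C-trifluoroacetylation of ring A by TFAA, tert-butylation of ring A during the ester cleavage, or acid-promoted migration of a benzyl group could outrun the ring closure. The fallback sets out from 19 and comes back to the route at 22. The tert-butyl ester would be cleaved with ZnBr2 in CH2Cl2 and acid 20 isolated. It would then be converted (EDC·HCl, HOBt, then 1.0 equiv of Me2NH at 0 °C, so that the active ester outcompetes the aryl carbonate) into the N,N-dimethylamide F3. Electrophilic amide activation (Tf2O, 2-fluoropyridine, CH2Cl2, −78 to 0 °C) would then close the same C4–C4a bond by an intramolecular Vilsmeier–Haack-type attack of ring A under buffered aprotic conditions. This gives the cyclic iminium triflate F4, which aqueous NaHCO3 hydrolyses to ketone 22.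

3. Step 5 (Suzuki–Miyaura coupling). Protodeboronation of the electron-rich boronate phenoxide and hydrodeiodination of 6 may outpace the slow transmetalation at the doubly ortho-substituted palladium centre. The fallback sets out from bromophenol 7 and iodide 6 and comes back to the route at 12, bypassing 9 and 10. Phenol 7 would first be acylated with benzyl chloroformate 11 and Et3N to benzyl 2-bromo-4-formylphenyl carbonate F5. F5 would be stannylated (Bu3SnSnBu3, Pd(PPh3)4, toluene, 110 °C) to benzyl 4-formyl-2-(tributylstannyl)phenyl carbonate F6. A base-free Stille coupling of F6 with iodide 6 (Pd(PPh3)4, CuI, DMF, 80 °C) would give 12 directly, with no phenoxide and no boron species involved.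

Further compounds
F1 | step 9 | tert-butyl (3S)-3-[4-(benzyloxycarbonyloxy)-3-(5,7,4'-tri-O-benzylapigenin-6-yl)phenyl]-3-(trichlorosilyloxy)propanoate | CC(C)(C)OC(=O)C[C@H](O[Si](Cl)(Cl)Cl)c1ccc(OC(=O)OCc2ccccc2)c(-c2c(OCc3ccccc3)cc3oc(-c4ccc(OCc5ccccc5)cc4)cc(=O)c3c2OCc2ccccc2)c1
F2 | step 9 | tert-butyl (3S)-3-[4-(benzyloxycarbonyloxy)-3-(5,7,4'-tri-O-benzylapigenin-6-yl)phenyl]-3-hydroxypropanoate | CC(C)(C)OC(=O)C[C@H](O)c1ccc(OC(=O)OCc2ccccc2)c(-c2c(OCc3ccccc3)cc3oc(-c4ccc(OCc5ccccc5)cc4)cc(=O)c3c2OCc2ccccc2)c1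
F3 | step 10 | (3S)-3-[3,5-bis(benzyloxy)phenoxy]-3-[4-(benzyloxycarbonyloxy)-3-(5,7,4'-tri-O-benzylapigenin-6-yl)phenyl]-N,N-dimethylpropanamide | CN(C)C(=O)C[C@H](Oc1cc(OCc2ccccc2)cc(OCc2ccccc2)c1)c1ccc(OC(=O)OCc2ccccc2)c(-c2c(OCc3ccccc3)cc3oc(-c4ccc(OCc5ccccc5)cc4)cc(=O)c3c2OCc2ccccc2)c1
F4 | step 10 | N-{(2S)-5,7-bis(benzyloxy)-2-[4-(benzyloxycarbonyloxy)-3-(5,7,4'-tri-O-benzylapigenin-6-yl)phenyl]chroman-4-ylidene}-N-methylmethanaminium trifluoromethanesulfonate | C[N+](C)=C1C[C@@H](c2ccc(OC(=O)OCc3ccccc3)c(-c3c(OCc4ccccc4)cc4oc(-c5ccc(OCc6ccccc6)cc5)cc(=O)c4c3OCc3ccccc3)c2)Oc2cc(OCc3ccccc3)cc(OCc3ccccc3)c21.[O-]S(=O)(=O)C(F)(F)F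
F5 | step 5 | benzyl 2-bromo-4-formylphenyl carbonate | O=Cc1ccc(OC(=O)OCc2ccccc2)c(Br)c1
F6 | step 5 | benzyl 4-formyl-2-(tributylstannyl)phenyl carbonate | O=Cc1ccc(OC(=O)OCc2ccccc2)c([Sn](CCCC)(CCCC)CCCC)c1
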